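## Retrosynthetic overview
1. Side chain last: the (5''E)-7''-hydroxy unit comes from the intact geranyl chain of (2S)-6-geranylhomoeriodictyol by a singlet-oxygen (Schenck) ene reaction, the likely natural oxidation.
2. Ring C is the only ring built. The O1–C2 bond is cut back to the open, fully unprotected 3'-geranylchalcone, and closure is a chalcone-isomerase-type 6-endo oxa-Michael addition. A chiral bifunctional catalyst must select both the 6'-OH (giving 6-geranyl) and one enone face (giving 2S).
3. Chalcone Cα=Cβ: Claisen–Schmidt condensation of 3-geranylphloroacetophenone with vanillin, both unprotected, through a lithium polyanion.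
4. Aryl–geranyl bond: direct C-geranylation of phloroacetophenone, where ring symmetry allows only one mono-C isomer.
5. Rings A and B are bought, and no protecting groups are used.

Assumption: the sense of induction of the cinchona thiourea on this substrate is not known. The quinidine-derived catalyst is written. If CD shows the R product, its quinine-derived pseudoenantiomer is used instead (2S shows a positive band near 330 nm and a negative band near 290 nm).

## Route

Step 1
Reactants: 1 2,4,6-trihydroxyacetophenone (phloroacetophenone, dried, 1.5 equiv); 2 geranyl bromide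
Product: 3 1-[3-[(2E)-3,7-dimethylocta-2,6-dienyl]-2,4,6-trihydroxyphenyl]ethanone (3-geranylphloroacetophenone)
Conditions: K2CO3 (1 equiv), acetone, reflux, 6 h
Reagents that add atoms: none
Why: C-alkylation of the ambident phloroglucinol-type phenolate by SN2 on the soft allylic bromide (the chemical counterpart of aromatic prenyl transfer) gives a single mono-C-geranyl isomer because the two free ring positions are equivalent, keeps the E-alkene, and is held at mono-alkylation by the excess of 1.

Step 2
Reactants: 3 3-geranylphloroacetophenone; 4 vanillin (1.2 equiv)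
Product: 6 (E)-1-[3-[(2E)-3,7-dimethylocta-2,6-dienyl]-2,4,6-trihydroxyphenyl]-3-(4-hydroxy-3-methoxyphenyl)prop-2-en-1-one (3'-geranylchalcone), via aldol adduct 5 (not isolated)
Conditions: LiHMDS (6 equiv in all; 4 pre-lithiated separately), THF, −78 °C to rt, 16 h; inverse quench into ice-cold 1 M HCl (pH ≤ 3)
Reagents that add atoms: none
Why: This is a Claisen–Schmidt condensation (directed aldol, then E1cB) run on the lithium polyanion, a known remedy for the failure of aqueous-hydroxide condensations of unprotected prenylated phloroacetophenones: excess LiHMDS ionises all phenols and then forms the methyl-ketone enolate, which adds to lithium vanillinate, and dehydration of 5 (completed in the acid quench through its p-hydroxybenzylic position) gives only the E-enone with no stereocentre, while the jump from strong base to pH ≤ 3 avoids the pH 7–11 window in which 6 closes racemically.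

Step 3
Reactants: 6 3'-geranylchalcone
Product: 7 (2S)-6-[(2E)-3,7-dimethylocta-2,6-dienyl]-5,7-dihydroxy-2-(4-hydroxy-3-methoxyphenyl)chroman-4-one ((2S)-6-geranylhomoeriodictyol, 3'-O-methyldiplacone)
Conditions: 1-[3,5-bis(trifluoromethyl)phenyl]-3-[(9R)-6'-methoxycinchonan-9-yl]thiourea (15 mol %), PhMe/MTBE 3:1 (0.02 M), −20 °C, 72 h; cold 5 % citric acid wash; SiO2 (removes the minor 8-geranyl isomer)
Reagents that add atoms: none
Why: Proposed new method: the catalyst copies chalcone isomerase, its thiourea N–H bonds polarising the carbonyl oxygen while the quinuclidine nitrogen takes the proton of the open 6'-OH (the 2'-OH is shielded by the geranyl group and buttressed into the C=O chelate, which is why 3'-prenyl-2',4',6'-trihydroxychalcones already prefer the 6-substituted flavanone), so the ion-paired phenoxide adds to one face of Cβ and sets C-2 as S, the ammonium protonates the enolate, and the 5-OH···O=C chelate makes closure effectively irreversible at −20 °C; the closest known reaction type is the cinchona-alkaloid- and cinchona-thiourea-catalysed intramolecular oxa-Michael addition of 2-hydroxyaryl enones to chromanones and flavanones.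

Step 4
Reactants: 7 (2S)-6-geranylhomoeriodictyol
Product: 9 tomentodiplacone B, (2S)-5,7-dihydroxy-2-(4-hydroxy-3-methoxyphenyl)-6-[(2E,5E)-7-hydroxy-3,7-dimethylocta-2,5-dienyl]chroman-4-one, via tertiary allylic hydroperoxide 8 (not isolated)
Conditions: O2 (1 atm), TPP (0.5 mol %), CH2Cl2, −10 °C, LED > 550 nm, to about 65 % conversion; then PPh3 (1.1 equiv), 0 °C; SiO2, then prep HPLC, with recovered 7 recycled
Reagents that add atoms: dioxygen (as singlet oxygen), O=O
Why: In this Schenck ene reaction singlet oxygen attacks the less shielded terminal trisubstituted alkene, binds at C-7'' and takes an allylic hydrogen from C-5'', which moves the double bond to C-5''=C-6'' with E geometry and gives 8, reduced by PPh3 with retention of the C–O bond; no stereocentre is created because C-7'' carries two methyls, and the neutral aprotic medium and long-wavelength light leave the base- and UV-labile C-2 centre untouched.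

## Compound list
1 | 2,4,6-trihydroxyacetophenone | CC(=O)c1c(O)cc(O)cc1O | starting material
2 | geranyl bromide | CC(C)=CCC/C(C)=C/CBr | starting material
3 | 3-geranyl-2,4,6-trihydroxyacetophenone | CC(=O)c1c(O)cc(O)c(C/C=C(\C)CCC=C(C)C)c1O | intermediate
4 | vanillin | COc1cc(C=O)ccc1O | starting material
5 | racemic aldol adduct, 1-(3-geranyl-2,4,6-trihydroxyphenyl)-3-hydroxy-3-(4-hydroxy-3-methoxyphenyl)propan-1-one | COc1cc(C(O)CC(=O)c2c(O)cc(O)c(C/C=C(\C)CCC=C(C)C)c2O)ccc1O | intermediate
6 | (E)-3'-geranyl-2',4',6',4-tetrahydroxy-3-methoxychalcone | COc1cc(/C=C/C(=O)c2c(O)cc(O)c(C/C=C(\C)CCC=C(C)C)c2O)ccc1O | intermediate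
7 | (2S)-6-geranylhomoeriodictyol (3'-O-methyldiplacone) | COc1cc([C@@H]2CC(=O)c3c(cc(O)c(C/C=C(\C)CCC=C(C)C)c3O)O2)ccc1O | intermediate
8 | (2S)-6-[(2E,5E)-7-hydroperoxy-3,7-dimethylocta-2,5-dienyl]homoeriodictyol | COc1cc([C@@H]2CC(=O)c3c(cc(O)c(C/C=C(\C)C/C=C/C(C)(C)OO)c3O)O2)ccc1O | intermediate
9 | tomentodiplacone B | COc1cc([C@@H]2CC(=O)c3c(cc(O)c(C/C=C(\C)C/C=C/C(C)(C)O)c3O)O2)ccc1O | target

## Step count
Total steps: 4. Longest linear sequence: 4 (1 → 3 → 6 → 7 → 9).

## Steps most likely to fail

**Step 3 (ee and 6-/8-selectivity).**
- Risks: unactivated chalcones give only moderate ee with small-molecule catalysts. The 2',6'-dihydroxychalcone also closes by itself. The amine can racemise the 4'-hydroxyflavanone by ring opening through its phenolate (quinone methide).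
- Fallback: it sets out from 6 and returns at 7, replacing asymmetric catalysis by resolution with recycling. Chalcone 6 is closed without a chiral catalyst (NaOAc, EtOH, reflux) to racemic 6-geranylhomoeriodictyol F1. This is resolved by preparative chiral SFC on an amylose carbamate phase into 7 and (2R)-6-geranylhomoeriodictyol F2.
- Recycling: F2 is reopened with cold concentrated KOH to the polyanion of 6 and recovered by inverse quench into cold acid.

**Step 4 (site and regioselectivity).**
- Risks: both trisubstituted alkenes react, and the terminal one gives tertiary and secondary hydroperoxides in roughly equal amounts. About 25–35 % of 9 per pass is realistic.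
- Fallback: it sets out from 1 and returns at 9, oxidising the chain before it is attached.
- Purchased geranyl acetate F3 has its 2,3-alkene deactivated by the allylic acetate, so photooxygenation (TPP, O2, hν) occurs only at the 6,7-alkene. This gives (2E,5E)-7-hydroperoxy-3,7-dimethylocta-2,5-dienyl acetate F4.
- PPh3 reduces it to (2E,5E)-7-hydroxy-3,7-dimethylocta-2,5-dienyl acetate F5, which is separated from its secondary regioisomer at this cheap stage.
- Tsuji–Trost C-allylation of 1 with F5 (Pd(PPh3)4, K2CO3, THF; attack at the primary terminus with retention of the E-alkene) gives 3-[(2E,5E)-7-hydroxy-3,7-dimethylocta-2,5-dienyl]-2,4,6-trihydroxyacetophenone F6.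
- LiHMDS (7 equiv) and 4, as in step 2, give the side-chain-oxidised chalcone F7. The catalyst of step 3 closes F7 directly to 9, so the stereocentre is set in the last operation.

**Step 2 (polyanion condensation).**
- Risks: poor solubility of the polyanion, low electrophilicity of lithium vanillinate, and retro-aldol cleavage.
- Fallback: it sets out from 3 and 4 and returns at 6, using the classical protected condensation.
- Ketone 3 with MOMCl and i-Pr2NEt gives 3-geranyl-2-hydroxy-4,6-bis(methoxymethoxy)acetophenone F8. Vanillin 4 gives 3-methoxy-4-(methoxymethoxy)benzaldehyde F9 in the same way.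
- KOH in aqueous EtOH at rt condenses them to the tris-MOM chalcone F10. HCl in MeOH at rt removes the three acetals to give 6, which does not cyclise appreciably in acid.

## Further compounds
F1 | step 3 | racemic 6-geranylhomoeriodictyol | COc1cc(C2CC(=O)c3c(cc(O)c(C/C=C(\C)CCC=C(C)C)c3O)O2)ccc1O
F2 | step 3 | (2R)-6-geranylhomoeriodictyol | COc1cc([C@H]2CC(=O)c3c(cc(O)c(C/C=C(\C)CCC=C(C)C)c3O)O2)ccc1O
F3 | step 4 | geranyl acetate (purchased) | CC(C)=CCC/C(C)=C/COC(C)=O
F4 | step 4 | (2E,5E)-7-hydroperoxy-3,7-dimethylocta-2,5-dienyl acetate | CC(=O)OC/C=C(\C)C/C=C/C(C)(C)OO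
F5 | step 4 | (2E,5E)-7-hydroxy-3,7-dimethylocta-2,5-dienyl acetate | CC(=O)OC/C=C(\C)C/C=C/C(C)(C)O
F6 | step 4 | 3-[(2E,5E)-7-hydroxy-3,7-dimethylocta-2,5-dienyl]-2,4,6-trihydroxyacetophenone | CC(=O)c1c(O)cc(O)c(C/C=C(\C)C/C=C/C(C)(C)O)c1O
F7 | step 4 | (E)-3'-[(2E,5E)-7-hydroxy-3,7-dimethylocta-2,5-dienyl]-2',4',6',4-tetrahydroxy-3-methoxychalcone | COc1cc(/C=C/C(=O)c2c(O)cc(O)c(C/C=C(\C)C/C=C/C(C)(C)O)c2O)ccc1O
F8 | step 2 | 3-geranyl-2-hydroxy-4,6-bis(methoxymethoxy)acetophenone | CC(=O)c1c(OCOC)cc(OCOC)c(C/C=C(\C)CCC=C(C)C)c1O
F9 | step 2 | 3-methoxy-4-(methoxymethoxy)benzaldehyde | COCOc1ccc(C=O)cc1OC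
F10 | step 2 | (E)-3'-geranyl-2'-hydroxy-3-methoxy-4,4',6'-tris(methoxymethoxy)chalcone | COCOc1ccc(/C=C/C(=O)c2c(OCOC)cc(OCOC)c(C/C=C(\C)CCC=C(C)C)c2O)cc1OC
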